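**Synthetic plan**

1. Locants (target): C1 = C(Et)(styryl), C2H=C3(Me), C4 and C5 = ring-fusion CH (C4 beside C3), C6 = C(Et)(CO2H); C7 = CHMe on C5, C8 = C=O, C9 = CHMe on C4. Cuts, in retrosynthetic order: C7–C8 and C7–CH3 (Dieckmann condensation, methylation); the styrene C=C (olefination of a C1 formyl group); then, after rejoining that formyl carbon to C9 and to the carboxyl oxygen, C1–C(formyl) and C4–C9 (intramolecular Diels–Alder); finally C1–C6 and C4–C5 (intermolecular Diels–Alder).
2. Enabling feature: on the cyclohexene ring the styryl group at C1 and the C4–C9 bond stand cis-1,4 across C2=C3(Me), and both are cis to the CO2H on C6 next to C1. This is the footprint of a bicyclo[2.2.2]oct-2-ene whose two-carbon bridge has been severed, and the C6 carboxyl is placed to carry that bridge in as an enol ester.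
3. Forward ring order: cyclohexene first (catalytic asymmetric [4+2]); then γ-lactone and bicyclo[2.2.2]octene bridge together (tethered [4+2]); both reopened by methanolysis and retro-aldol cleavage; cyclopentanone last.
4. Stereochemistry: C6 and C5 from the enantioselective cycloaddition (trans CO2H/arm relation from the E enal); C1 and C4 from the carboxyl tether, on its own face; C7 and C9 by base equilibration to the all-trans ketone; the E styrene from the olefination.

Key step: step 9

Convention: with the six-membered ring drawn flat and numbered C1 to C6 clockwise, β means toward the viewer and α away; the target then carries 1β-Et, 1α-styryl, 6β-Et, 6α-CO2H, 5β-C7 and 4α-C9.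

Assumption: the (S)-oxazaborolidinium catalyst of step 3 is taken to give the drawn enantiomer of 6, following the formyl C–H···O binding model for α-substituted enals; if the sense proves opposite at that stage, the (R)-catalyst is used and nothing else changes.

**Route**

Step 1
Reactants: 1 (E)-hex-3-en-2-one
Product: 2 (E)-2-(triisopropylsilyloxy)hexa-1,3-diene
Conditions: TIPSOTf, Et3N, CH2Cl2, 0 °C
Reagents that add atoms: triisopropylsilyl trifluoromethanesulfonate, CC(C)[Si](OS(=O)(=O)C(F)(F)F)(C(C)C)C(C)C
Why: Soft enolisation of the methyl ketone with a silyl triflate and an amine base (kinetic silyl enol ether formation) should remove a methyl proton rather than the γ-proton and so give the cross-conjugated 2-silyloxy diene with the E alkene untouched.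

Step 2
Reactants: 3 2-ethylacrolein (4 equiv); 4 methyl but-3-enoate
Product: 5 methyl (E)-4-formylhex-3-enoate
Conditions: second-generation Hoveyda-Grubbs catalyst RuCl2(H2IMes)(=CH-C6H4-2-OiPr) (5 mol %), 1,4-benzoquinone (10 mol %), CH2Cl2, 40 °C
Reagents that add atoms: none
Why: Olefin cross-metathesis of a fast-reacting terminal alkene with an excess of a 1,1-disubstituted enal is a selective pairing that should give the trisubstituted enal with CHO trans to the new chain (E), while benzoquinone suppresses alkene migration toward the ester.

Step 3
Reactants: 2 (E)-2-(triisopropylsilyloxy)hexa-1,3-diene (1.5 equiv); 5 methyl (E)-4-formylhex-3-enoate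
Product: 6 methyl 2-[1α,6β-diethyl-6α-formyl-3-(triisopropylsilyloxy)cyclohex-2-en-5β-yl]acetate
Conditions: (S)-3,3-diphenyl-1-(2-methylphenyl)tetrahydro-1H,3H-pyrrolo[1,2-c][1,3,2]oxazaborole (20 mol %), Tf2NH (18 mol %), CH2Cl2, -78 to -40 °C
Reagents that add atoms: none
Why: In this catalytic enantioselective Diels–Alder reaction (chiral oxazaborolidinium activation of the enal) the silyloxy group and the terminal ethyl of the diene both send its CH2 terminus to the enal β-carbon (para/ortho adduct), suprafacial addition keeps CHO trans to the CH2CO2Me arm, the catalyst face sets the absolute configuration at C6 and C5, and the endo approach of CHO sets the C1 centre, which step 4 removes.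

Step 4
Reactants: 6 methyl 2-[1α,6β-diethyl-6α-formyl-3-(triisopropylsilyloxy)cyclohex-2-en-5β-yl]acetate
Product: 7 methyl 2-(1,6β-diethyl-6α-formyl-3-oxocyclohex-1-en-5β-yl)acetate
Conditions: Pd(OAc)2 (1.1 equiv), MeCN, 25 to 40 °C
Reagents that add atoms: none
Why: In the Saegusa–Ito oxidation the divalent palladium enolate formed from the regiodefined silyl enol ether can undergo β-hydride elimination only toward the ethyl-bearing CH, so the 3-ethyl enone should form and the C1 stereocentre is erased.

Step 5
Reactants: 7 methyl 2-(1,6β-diethyl-6α-formyl-3-oxocyclohex-1-en-5β-yl)acetate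
Product: 9 methyl 2-[1,6β-diethyl-6α-formyl-3-(trifluoromethanesulfonyloxy)cyclohexa-1,3-dien-5β-yl]acetate, via potassium dienolate 8 (not isolated)
Conditions: KN(SiMe3)2 (1.05 equiv), THF, -78 °C; then PhNTf2, -78 to -20 °C
Reagents that add atoms: N-phenylbis(trifluoromethanesulfonimide), O=S(=O)(N(c1ccccc1)S(=O)(=O)C(F)(F)F)C(F)(F)F
Why: Kinetic deprotonation of the enone at the ring CH2 gives the cross-conjugated dienolate, which is O-sulfonylated (enol triflate formation), while the aldehyde on a quaternary carbon cannot enolise and is too hindered for aldol addition at -78 °C and the ester CH2 is less acidic than the ketone α′ position.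

Step 6
Reactants: 9 methyl 2-[1,6β-diethyl-6α-formyl-3-(trifluoromethanesulfonyloxy)cyclohexa-1,3-dien-5β-yl]acetate
Product: 10 methyl 2-(1,6β-diethyl-6α-formyl-3-methylcyclohexa-1,3-dien-5β-yl)acetate
Conditions: MeZnCl (2 equiv), Pd(PPh3)4 (5 mol %), THF, 0 to 23 °C
Reagents that add atoms: methylzinc chloride, C[Zn]Cl
Why: Negishi coupling of the dienyl triflate at zerovalent palladium should install the C3 methyl group, since organozinc halides leave the aldehyde and ester alone and the reaction runs at room temperature, below the onset of a 1,5-formyl shift in this 5-formylcyclohexa-1,3-diene.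

Step 7
Reactants: 10 methyl 2-(1,6β-diethyl-6α-formyl-3-methylcyclohexa-1,3-dien-5β-yl)acetate
Product: 11 1,6β-diethyl-5β-(2-methoxy-2-oxoethyl)-3-methylcyclohexa-1,3-diene-6α-carboxylic acid
Conditions: NaClO2, NaH2PO4, 2-methyl-2-butene (20 equiv), t-BuOH/H2O, 0 to 23 °C
Reagents that add atoms: sodium chlorite, [Na+].[O-]Cl=O
Why: The Pinnick oxidation is selective for the aldehyde, and the large excess of 2-methyl-2-butene traps hypochlorous acid before it can attack the ring diene.

Step 8
Reactants: 11 1,6β-diethyl-5β-(2-methoxy-2-oxoethyl)-3-methylcyclohexa-1,3-diene-6α-carboxylic acid; 12 ethyl 2-formylpropanoate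
Product: 15 (E)-3-ethoxy-2-methyl-3-oxoprop-1-en-1-yl 1,6β-diethyl-5β-(2-methoxy-2-oxoethyl)-3-methylcyclohexa-1,3-diene-6α-carboxylate, via acid chloride 13 (not isolated), via sodium enolate 14 (not isolated)
Conditions: 11, 1-chloro-N,N,2-trimethylprop-1-en-1-amine (1.2 equiv), CH2Cl2, 0 to 23 °C; separately 12, NaH, THF, 0 °C; combine, THF, 0 to 23 °C
Reagents that add atoms: none
Why: Acid chloride formation with the α-chloroenamine is neutral (no HCl, so no acid-induced diene migration), and O-acylation of the ambident formyl-ester enolate at its oxygen terminus is the normal course with acyl chlorides; the enol ester is drawn E, but either geometry serves because the centre it controls is erased in step 10.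

Step 9
Reactants: 15 (E)-3-ethoxy-2-methyl-3-oxoprop-1-en-1-yl 1,6β-diethyl-5β-(2-methoxy-2-oxoethyl)-3-methylcyclohexa-1,3-diene-6α-carboxylate
Product: 16 tricyclic γ-lactone (2-oxaisotwistene): bicyclo[2.2.2]oct-2-ene with bridgeheads C1 (Et) and C4 (H), bridges C2=C3(Me), C6(Et)–C5(β-CH2CO2Me) and CH(O)–C(Me)(CO2Et), the lactone running C6–C(=O)–O–CH
Conditions: 1,2-dichlorobenzene (0.005 M), BHT (10 mol %), 160 °C, Ar
Reagents that add atoms: none
Why: This is a thermal intramolecular Diels–Alder reaction, a concerted suprafacial [4+2] cycloaddition between the s-cis-locked ring diene (C1=C2–C3=C4) and the tethered β-acyloxy-methacrylate, whose O-bearing carbon bonds to C1 and whose α-carbon bonds to C4. The closest known reaction type is the intramolecular Diels–Alder reaction of cyclohexa-1,3-dienes carrying a dienophile on a three-atom chain at the sp3 carbon next to the diene (isotwistene-forming cycloadditions, as with masked o-benzoquinones), together with the use of β-acyloxyacrylates as dienophiles. The γ-lactone closes in the fused mode as a five-membered ring (C6, carbonyl C, O, CH–O, C1) because the short tether reaches only the adjacent diene terminus, and the bicyclo[2.2.2]oct-2-ene closes in the bridged mode as the new six-membered ring spanning C1 and C4. The quaternary C1 and C4 are controlled by the anchoring of the tether on C6, which forces both new bonds onto the carboxyl (α) face and so anti to the CH2CO2Me arm on C5; the CH–O centre is fixed by the lactone (oxygen syn to the C6 bridge) and the C(Me)CO2Et centre by the enol ester geometry, and both of these are deleted in step 10. The step needs regio- and π-facial selectivity, and both are secured geometrically by the acyloxy tether even though it overrides the electronic preference of the diene. High dilution, a radical inhibitor and the lowest workable temperature should hold back oligomerisation and 1,5-hydrogen migration in the diene.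

Step 10
Reactants: 16 tricyclic γ-lactone (2-oxaisotwistene)
Product: 18 aldehyde triester: cyclohex-2-ene with C1(β-Et)(α-CHO), C3-Me, C4(α-CH(Me)CO2Me), C5(β-CH2CO2Me) and C6(β-Et)(α-CO2Me), via ring-opened sodium alkoxide 17 (not isolated)
Conditions: NaOMe (4 equiv), MeOH, 23 to 50 °C; then aq. NH4Cl
Reagents that add atoms: methanol, CO, delivered as sodium methoxide, [Na+].[O-]C
Why: Methoxide opens the lactone by transesterification, and the released alkoxide, β to the bridge ester and flanked by two fully substituted carbons, should undergo retro-aldol cleavage driven by relief of bicyclic strain and by protonation of the ester enolate in methanol; the ethyl ester exchanges to methyl, the new aldehyde cannot enolise, C1, C4, C5 and C6 are untouched, and the propanoate α-centre forms as a mixture that step 13 corrects.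

Step 11
Reactants: 18 aldehyde triester; 19 diethyl benzylphosphonate (1.5 equiv)
Product: 21 (E)-styryl triester: as 18 with C1(α-CH=CHPh) in place of CHO, via sodium phosphonate carbanion 20 (not isolated)
Conditions: 19, NaN(SiMe3)2 (1.4 equiv), THF, 0 °C; then 18, -20 to 23 °C
Reagents that add atoms: none
Why: Horner–Wadsworth–Emmons olefination with the semistabilised benzylphosphonate anion should give the E styrene, and preforming the anion with a slight deficit of base leaves no free amide to enolise the three esters.

Step 12
Reactants: 21 (E)-styryl triester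
Product: 23 trans-hydrindanone β-keto ester: C7(Me)(CO2Me), C8=O, C9H(Me), with C1(β-Et)(α-styryl) and C6(β-Et)(α-CO2Me), via sodium keto ester enolate 22 (not isolated)
Conditions: NaH (1.3 equiv), MeOH (0.1 equiv), THF, 65 °C; then MeI (5 equiv), 0 to 23 °C
Reagents that add atoms: iodomethane, CI
Why: Under equilibrating Dieckmann conditions only attack of the CH2CO2Me enolate on the CH(Me)CO2Me ester gives a β-keto ester that is held as its enolate, the trans-disposed arms close to the trans-fused five-membered ring, and C-methylation of that enolate follows in the same flask with little free alkoxide left to reopen the quaternised product (configuration at C7 is immaterial).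

Step 13
Reactants: 23 trans-hydrindanone β-keto ester
Product: 25 all-trans keto methyl ester (methyl ester of the target), via α-epimeric keto ester 24 (not isolated)
Conditions: LiCl (5 equiv), H2O (2 equiv), DMSO, 150 °C; then NaOMe (0.3 equiv), MeOH, 23 °C
Reagents that add atoms: none
Why: Krapcho demethoxycarbonylation (chloride attack on the methyl of the activated ester, then loss of CO2) spares the unactivated hindered ester, and alkoxide-mediated enolisation should then settle C7 and C9 with each methyl trans to the neighbouring ring bond, the thermodynamic all-trans arrangement on the rigid trans-hydrindanone.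

Step 14
Reactants: 25 all-trans keto methyl ester
Product: 26 dinorspiculoic acid A
Conditions: LiI (10 equiv), pyridine, 115 °C; then 1 M HCl
Reagents that add atoms: none
Why: SN2 O-demethylation by iodide attacks the unhindered methyl group instead of the shielded carbonyl of the ester on quaternary C6, and the ketone α-centres already sit at their equilibrium configuration, so the basic medium cannot degrade them.

**Compound list**

1 | (E)-hex-3-en-2-one | CC/C=C/C(C)=O | starting material
2 | (E)-2-(triisopropylsilyloxy)hexa-1,3-diene | C=C(O[Si](C(C)C)(C(C)C)C(C)C)/C=C/CC | intermediate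
3 | 2-ethylacrolein | C=C(CC)C=O | starting material
4 | methyl but-3-enoate | C=CCC(=O)OC | starting material
5 | methyl (E)-4-formylhex-3-enoate | O=C/C(CC)=C/CC(=O)OC | intermediate
6 | methyl 2-[1α,6β-diethyl-6α-formyl-3-(triisopropylsilyloxy)cyclohex-2-en-5β-yl]acetate (C1 drawn as the endo adduct; removed in step 4) | CC[C@@]1(C=O)[C@H](CC)C=C(O[Si](C(C)C)(C(C)C)C(C)C)C[C@H]1CC(=O)OC | intermediate
7 | methyl 2-(1,6β-diethyl-6α-formyl-3-oxocyclohex-1-en-5β-yl)acetate | CC[C@@]1(C=O)C(CC)=CC(=O)C[C@H]1CC(=O)OC | intermediate
8 | potassium dienolate of 7 (not isolated) | CC[C@@]1(C=O)C(CC)=CC([O-])=C[C@H]1CC(=O)OC.[K+] | intermediate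
9 | methyl 2-[1,6β-diethyl-6α-formyl-3-(trifluoromethanesulfonyloxy)cyclohexa-1,3-dien-5β-yl]acetate | CC[C@@]1(C=O)C(CC)=CC(OS(=O)(=O)C(F)(F)F)=C[C@H]1CC(=O)OC | intermediate
10 | methyl 2-(1,6β-diethyl-6α-formyl-3-methylcyclohexa-1,3-dien-5β-yl)acetate | CC[C@@]1(C=O)C(CC)=CC(C)=C[C@H]1CC(=O)OC | intermediate
11 | 1,6β-diethyl-5β-(2-methoxy-2-oxoethyl)-3-methylcyclohexa-1,3-diene-6α-carboxylic acid | CC[C@@]1(C(=O)O)C(CC)=CC(C)=C[C@H]1CC(=O)OC | intermediate
12 | ethyl 2-formylpropanoate | CCOC(=O)C(C)C=O | starting material
13 | acid chloride of 11 (not isolated) | CC[C@@]1(C(=O)Cl)C(CC)=CC(C)=C[C@H]1CC(=O)OC | intermediate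
14 | sodium enolate of 12, sodium 3-ethoxy-2-methyl-3-oxoprop-1-en-1-olate (not isolated; drawn E) | CCOC(=O)/C(C)=C/[O-].[Na+] | intermediate
15 | (E)-3-ethoxy-2-methyl-3-oxoprop-1-en-1-yl ester of acid 11 | CC[C@@]1(C(=O)O/C=C(\C)C(=O)OCC)C(CC)=CC(C)=C[C@H]1CC(=O)OC | intermediate
16 | tricyclic γ-lactone (2-oxaisotwistene) with ethyl ester on the two-carbon bridge | CC[C@@]12C(=O)O[C@H]3[C@]1(CC)C=C(C)[C@H]([C@]3(C)C(=O)OCC)[C@H]2CC(=O)OC | intermediate
17 | ring-opened sodium alkoxide of 16 (not isolated) | CC[C@]1(C(=O)OC)[C@H](CC(=O)OC)[C@@H]2C(C)=C[C@@]1(CC)[C@H]([O-])[C@@]2(C)C(=O)OCC.[Na+] | intermediate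
18 | aldehyde triester (propanoate α-centre formed as a mixture; one epimer drawn) | CC[C@@]1(C(=O)OC)[C@](CC)(C=O)C=C(C)[C@H]([C@@H](C)C(=O)OC)[C@H]1CC(=O)OC | intermediate
19 | diethyl benzylphosphonate | CCOP(=O)(Cc1ccccc1)OCC | starting material
20 | sodium carbanion of 19 (not isolated) | CCOP(=O)([CH-]c1ccccc1)OCC.[Na+] | intermediate
21 | (E)-styryl triester | CC[C@@]1(C(=O)OC)[C@](CC)(/C=C/c2ccccc2)C=C(C)[C@H]([C@@H](C)C(=O)OC)[C@H]1CC(=O)OC | intermediate
22 | sodium enolate of the Dieckmann β-keto ester (not isolated) | CC[C@@]1(/C=C/c2ccccc2)C=C(C)[C@H]2[C@@H](C(C(=O)OC)=C([O-])[C@@H]2C)[C@]1(CC)C(=O)OC.[Na+] | intermediate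
23 | trans-hydrindanone β-keto ester, methylated at C7 (C7 configuration immaterial; C9 drawn in its final configuration) | CC[C@@]1(/C=C/c2ccccc2)C=C(C)[C@H]2[C@@H]([C@](C)(C(=O)OC)C(=O)[C@@H]2C)[C@]1(CC)C(=O)OC | intermediate
24 | keto methyl ester as a mixture of α-methyl epimers (not isolated) | CC[C@@]1(/C=C/c2ccccc2)C=C(C)[C@H]2[C@@H](C(C)C(=O)C2C)[C@]1(CC)C(=O)OC | intermediate
25 | all-trans keto methyl ester (methyl ester of the target) | CC[C@@]1(/C=C/c2ccccc2)C=C(C)[C@H]2[C@@H]([C@@H](C)C(=O)[C@@H]2C)[C@]1(CC)C(=O)OC | intermediate
26 | dinorspiculoic acid A | CC[C@@]1(/C=C/c2ccccc2)C=C(C)[C@H]2[C@@H]([C@@H](C)C(=O)[C@@H]2C)[C@]1(CC)C(=O)O | target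

**Step count**

Total steps: 14 (steps 1 and 2 are one-step branches that converge in step 3).
Longest linear sequence: 13 steps (from 3 and 4 through steps 2 to 14; equally from 1 through steps 1 and 3 to 14).

**Steps most likely to fail**

Step 9 (tethered cycloaddition). The trisubstituted push-pull dienophile, the need to populate the less favoured ester rotamer and the two quaternary carbons formed may make ring closure slower than 1,5-hydrogen migration around the diene or thermal breakdown of the enol ester. The fallback sets out from acid 11 and activates the dienophile as an enal instead of an enoate. Commercial 3-ethoxy-2-methylacrolein (CCO/C=C(\C)C=O) is hydrolysed with aqueous NaOH and dried to give sodium 2-methyl-3-oxoprop-1-en-1-olate F1. This is O-acylated with acid chloride 13 (made from 11 as in step 8) to give the acyloxy-methacrolein enol ester F2. The more electron-poor dienophile should cyclise in toluene at about 80 to 110 °C to the lactone aldehyde F3. Pinnick oxidation (NaClO2, NaH2PO4, 2-methyl-2-butene) would give the lactone acid F4, and TMSCHN2 in MeOH/toluene the lactone methyl ester F5. F5 is submitted to the conditions of step 10 and rejoins the route at 18.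

Step 10 (lactone opening and retro-aldol cleavage). Methanolysis of the hindered lactone is reversible, so re-closure of the hydroxy ester may outrun carbon–carbon cleavage, or the aldol may re-form from the product. The fallback sets out from 16 and makes the opening irreversible by saponification: KOH in aqueous MeOH at 60 °C opens the lactone as a carboxylate, the alkoxide fragments, and the remaining esters are hydrolysed. Acidification gives the aldehyde triacid F6, which may rest as its lactol. Exhaustive O-methylation of the carboxylates (MeI, K2CO3, DMF, 23 °C) returns to the route at 18.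

Step 11 (olefination). Addition of the phosphonate anion to a neopentyl aldehyde lodged between two fully substituted carbons may be slow. Proton transfer from the propanoate arm could then lead to re-aldolisation and relactonisation, or to premature ring closure. The fallback sets out from 18 and builds the styrene under non-basic conditions. Takai iodo-olefination (CHI3, divalent chromium as CrCl2, THF, 0 to 23 °C) should give the (E)-vinyl iodide F7. Suzuki–Miyaura coupling with phenylboronic acid (Pd(PPh3)4, K3PO4, THF/H2O, 50 °C) then returns to the route at 21.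

**Further compounds**

F1 | step 9 | sodium 2-methyl-3-oxoprop-1-en-1-olate | [Na+].[O-]/C=C(\C)C=O
F2 | step 9 | (E)-2-methyl-3-oxoprop-1-en-1-yl ester of acid 11 | CC[C@@]1(C(=O)O/C=C(\C)C=O)C(CC)=CC(C)=C[C@H]1CC(=O)OC
F3 | step 9 | tricyclic γ-lactone with formyl group on the two-carbon bridge | CC[C@@]12C(=O)O[C@H]3[C@]1(CC)C=C(C)[C@H]([C@]3(C)C=O)[C@H]2CC(=O)OC
F4 | step 9 | tricyclic γ-lactone with carboxylic acid on the two-carbon bridge | CC[C@@]12C(=O)O[C@H]3[C@]1(CC)C=C(C)[C@H]([C@]3(C)C(=O)O)[C@H]2CC(=O)OC
F5 | step 9 | tricyclic γ-lactone with methyl ester on the two-carbon bridge | CC[C@@]12C(=O)O[C@H]3[C@]1(CC)C=C(C)[C@H]([C@]3(C)C(=O)OC)[C@H]2CC(=O)OC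
F6 | step 10 | aldehyde triacid corresponding to 18 (propanoic acid α-centre as a mixture) | CC[C@@]1(C(=O)O)[C@](CC)(C=O)C=C(C)[C@H](C(C)C(=O)O)[C@H]1CC(=O)O
F7 | step 11 | (E)-vinyl iodide corresponding to 21 | CC[C@@]1(C(=O)OC)[C@](CC)(/C=C/I)C=C(C)[C@H]([C@@H](C)C(=O)OC)[C@H]1CC(=O)OC
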